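## Structural features

Asperglaucin A is a 2-benzothiophen-1(3H)-one (numbering used throughout: C1 carbonyl, S2, C3, C3a, C4 to C7, C7a; carbinol carbon C1′). A five-membered thiolactone is fused along C3a–C7a to a benzene ring that is substituted at five of its six carbons: hydroxyls at C4 and C7 (a hydroquinone), a prenyl group at C6, and the only ring hydrogen at C5. The two stereocentres are adjacent: C3 (S), bonded to sulfur and the arene, and the exocyclic carbinol C1′ (R) bearing the pentyl chain. Their relationship is erythro, i.e. that of anti addition of S and O across an (E)-alkene or of inversion at one carbon of a trans-epoxide.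

Fragile groups:
- the hydroquinone (air oxidation to the quinone);
- the prenyl group ortho to C7–OH (acid closes a chroman);
- the thioester (nucleophiles);
- C3–H (benzylic and alpha to sulfur, so base can epimerise it);
- C1′–OH, which sits where, once deprotonated, it can take the acyl group from sulfur to give a six-membered lactone.

The real difficulty is twofold. The benzene ring has five different neighbours in a fixed order. In any arene-first plan the C3–S stereocentre must be made at a benzylic carbon flanked by C4–OH of an electron-rich ring, where ionisation to an ortho-quinone methide erases configuration.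

The key step exploits the edge O–C4–C5–C6–C7–O of the benzene ring. These four carbons with their para oxygens are the carbons of a 2-silyloxyfuran (ring oxygen ends on C4, silyloxy oxygen on C7, furan C3 substituent is the C6 prenyl). C3a=C7a, with an sp3 carbon on one side and an acyl carbon on the other, is a polarised ynoate whose polarity matches that of the furan. Because the ring is made last, C3 and C1′ can be set on an open chain where C3 is propargylic, not benzylic.

## Logic of the disconnections

**18 ⇒ 17.** The two O–Si bonds (at C7–O and C1′–O) are added back. The free C1′–OH beside the thioester and the free hydroquinone are the most fragile features, so they are unmasked last. There is no skeletal gain. The forward step needs a fluoride source that is mildly acidic and non-nucleophilic.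

**17 ⇒ 15 (through 16).** The S–C1(=O) bond is cut. Acyl transfer to sulfur is the one ring closure that does not touch C3. The thiolactone becomes an aryl ester next to a masked thiol on a simple pentasubstituted benzene. The forward step must free sulfur without acid damage to the prenyl group, and C1′–O must stay blocked so that the six-membered lactone cannot form.

**15 ⇒ 8 + 13 (through 14), the key disconnection.** The ring bonds C7–C7a and C4–C3a are cut and the C4 oxygen is reconnected to C7 as a furan oxygen. The arene falls into an achiral furan carrying only the prenyl group and an acyclic alkyne carrying both stereocentres; C3 becomes propargylic. The forward step needs one regiochemistry of cycloaddition and neutral conditions that leave the acidic γ-hydrogen of 8 alone.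

**13 ⇒ 10 + 11 (through 12); 10 ⇒ 9.** The furan C3–CH2 bond and then the O–Si bond are cut. A 3-bromo-2-silyloxyfuran is a regiodefined alpha-anion equivalent of a butenolide. The forward step needs halogen–metal exchange faster than silyl migration and SN2 rather than SN2′ alkylation.

**8 ⇒ 6 (through 7).** The alkyne–carboxyl bond is cut. A terminal alkyne tolerates thiolate chemistry whereas an ynoate would suffer conjugate addition, so sulfur must be in place before the ester. The forward acylation must not deprotonate the γ-carbon of its own product.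

**6 ⇒ 5 ⇒ 4.** The O–Si bond and then the C3–S bond are cut. SN2 opening of a trans-epoxide at its propargylic carbon gives the erythro S/O pair with inversion, so one epoxide supplies both stereocentres. The forward step needs attack at the propargylic carbon only and a medium too weakly basic for propargyl-to-allenyl isomerisation.

**4 ⇒ 3 ⇒ 2 ⇒ 1.** The alkyne carbon (one-carbon homologation of an aldehyde), the oxidation level, and the two C–O bonds of the epoxide are removed in turn. All chirality then comes from one catalytic, predictable epoxidation of a commercial allylic alcohol. The forward step needs the D-tartrate series.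

## Other disconnections considered

**Alternative 1:** (the first that comes to mind) Cut C3–S on a finished arene. Methyl 2-[(E)-hept-1-en-1-yl]-3,6-dimethoxybenzoate A1 would undergo Shi epoxidation (fructose-derived ketone, KHSO5) to the trans-epoxide A2. NaSH would then convert the ester to a thiocarboxylate that opens the benzylic epoxide 5-exo with inversion to the thiolactone A3. Grounds for preferring the chosen plan:
- Structure: the benzoate must be built by successive directed metalations, and the prenyl group cannot be present during asymmetric oxidation of the styrene (a trisubstituted alkene reacts faster), so it would have to be forced late onto a fully substituted ring.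
- Mechanism: the C–S bond forms at a benzylic carbon ortho to ring oxygen, where SN1 or quinone methide character threatens C3.
- Step economy: the methyl ethers would have to be removed through the quinone and re-reduction.

**Alternative 2:** (enzymatic) Set both stereocentres by reducing the C1′ carbonyl while C3 equilibrates. Racemic 3-hexanoyl-4,7-bis(methoxymethoxy)-6-prenyl-2-benzothiophen-1(3H)-one A4 would be reduced by a ketoreductase with NADPH recycling (dynamic reductive kinetic resolution) to the (3S,1′R) alcohol A5. Grounds for preferring the chosen plan: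
- The complete arene and thiolactone must exist before the key step, so the hardest ring is not addressed.
- A4 is a vinylogous β-keto thioester that should rest largely as a conjugated enol and can ring-open by retro-Claisen cleavage in buffer.
- An enzyme must be found that accepts an aryl ketone with two ortho substituents and gives the erythro isomer.
- Acidic removal of the acetals next to a prenyl group remains.

**Alternative 3:** (another ring-last plan) Dötz benzannulation. The carbene complex (CO)5Cr=C(OMe)C(=CH2)CH2CH=CMe2 A6 would combine with alkyne 8 and one CO ligand to give the 4-methoxyphenol A7, forming C7–C7a, C3a–C4 and C4–C5. Grounds for preferring the chosen plan: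
- It uses stoichiometric zerovalent chromium.
- Its regiochemistry rests only on the size difference of the two alkyne substituents and is unreliable for ynoates.
- The C7 oxygen emerges as a methyl ether whose cleavage is incompatible with the prenyl group and thioester.
- The furan route is metal-free, is polarity-controlled, and delivers a silyl ether.

Key step: step 9

Remark: 1, 9, 11 and the reagents named are taken as catalogue chemicals.

## Route

Step 1
Reactants: 1 (E)-oct-2-en-1-ol
Product: 2 [(2R,3R)-3-pentyloxiran-2-yl]methanol
Conditions: Ti(OiPr)4 (10 mol %), D-(−)-diethyl tartrate (12 mol %), t-BuOOH, 4 Å MS, CH2Cl2, −20 °C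
Reagents that add atoms: tert-butyl hydroperoxide, CC(C)(C)OO
Why: Sharpless asymmetric epoxidation; the D-(−)-tartrate catalyst delivers oxygen to the face of the (E)-allylic alcohol that gives the (2R,3R) epoxide (mirror image of the L-(+)-tartrate series), setting both C–O stereocentres, of which C3–O becomes the C1′ hydroxyl of the target.

Step 2
Reactants: 2 [(2R,3R)-3-pentyloxiran-2-yl]methanol
Product: 3 (2S,3R)-3-pentyloxirane-2-carbaldehyde
Conditions: TEMPO (10 mol %), PhI(OAc)2, CH2Cl2, rt
Reagents that add atoms: none
Why: Oxoammonium (TEMPO) oxidation of a primary alcohol stops at the aldehyde and is non-basic, so the epoxide is neither opened nor epimerised (the descriptor at C2 changes only through CIP priorities).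

Step 3
Reactants: 3 (2S,3R)-3-pentyloxirane-2-carbaldehyde
Product: 4 (2R,3R)-2-ethynyl-3-pentyloxirane
Conditions: dimethyl (1-diazo-2-oxopropyl)phosphonate, K2CO3, MeOH, 0 °C to rt
Reagents that add atoms: dimethyl (1-diazo-2-oxopropyl)phosphonate, COP(=O)(OC)C(=[N+]=[N-])C(C)=O
Why: Seyferth–Gilbert homologation in the Ohira–Bestmann variant (olefination to a diazoalkene, loss of N2, 1,2-hydrogen shift); the mild carbonate medium is known to leave trans-epoxy aldehydes configurationally intact.

Step 4
Reactants: 4 (2R,3R)-2-ethynyl-3-pentyloxirane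
Product: 5 (3S,4R)-3-[(triphenylmethyl)sulfanyl]non-1-yn-4-ol
Conditions: Ph3CSH (1.3 equiv), KOtBu (0.2 equiv), DMF, 0 °C to rt, argon
Reagents that add atoms: triphenylmethanethiol, SC(c1ccccc1)(c1ccccc1)c1ccccc1
Why: SN2 opening of the epoxide by the thiolate anti to the C–O bond at the propargylic carbon, which is activated by the adjacent π system and flanked by the small ethynyl group; inversion there gives (3S) while C4 keeps its oxygen and configuration (R), i.e. the erythro pair. Excess thiol protonates the alkoxide as it forms, so the medium never becomes basic enough for propargyl-to-allenyl isomerisation.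

Step 5
Reactants: 5 (3S,4R)-3-[(triphenylmethyl)sulfanyl]non-1-yn-4-ol
Product: 6 tert-butyl(dimethyl){[(3S,4R)-3-[(triphenylmethyl)sulfanyl]non-1-yn-4-yl]oxy}silane
Conditions: TBSCl, imidazole, DMAP (cat.), DMF, 40 °C
Reagents that add atoms: tert-butyl(chloro)dimethylsilane, CC(C)(C)[Si](C)(C)Cl
Why: Standard silylation of a secondary alcohol; the silyl ether blocks the oxygen that could later form a six-membered lactone or take the acyl group from sulfur.

Step 6
Reactants: 6 tert-butyl(dimethyl){[(3S,4R)-3-[(triphenylmethyl)sulfanyl]non-1-yn-4-yl]oxy}silane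
Product: 8 phenyl (4S,5R)-5-{[tert-butyl(dimethyl)silyl]oxy}-4-[(triphenylmethyl)sulfanyl]dec-2-ynoate, via lithium acetylide 7 (not isolated)
Conditions: n-BuLi (1.05 equiv), THF, −78 °C; then cannula addition to ClCO2Ph (1.5 equiv), THF, −78 °C
Reagents that add atoms: phenyl chloroformate, O=C(Cl)Oc1ccccc1
Why: Acylation of a lithium acetylide with a chloroformate; inverse addition at −78 °C keeps acetylide from meeting the product, whose γ-hydrogen is acidic, and from adding twice. The phenyl ester is chosen because it makes the alkyne a better dienophile and later yields to the thiol without any activating reagent.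

Step 7
Reactants: 9 3-bromofuran-2(5H)-one
Product: 10 [(3-bromofuran-2-yl)oxy]tri(propan-2-yl)silane
Conditions: TIPSOTf, Et3N, CH2Cl2, 0 °C
Reagents that add atoms: triisopropylsilyl trifluoromethanesulfonate, CC(C)[Si](OS(=O)(=O)C(F)(F)F)(C(C)C)C(C)C
Why: Soft enolisation of the butenolide (O-silylation, loss of a C5 proton) gives the aromatic 2-silyloxyfuran; the bulky silyl group makes it robust.

Step 8
Reactants: 10 [(3-bromofuran-2-yl)oxy]tri(propan-2-yl)silane; 11 1-bromo-3-methylbut-2-ene
Product: 13 {[3-(3-methylbut-2-en-1-yl)furan-2-yl]oxy}tri(propan-2-yl)silane, via 3-lithio-2-silyloxyfuran 12 (not isolated)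
Conditions: n-BuLi (1.05 equiv), THF, −78 °C; then 11, −78 to 0 °C
Reagents that add atoms: none
Why: Bromine–lithium exchange of a 3-bromo-2-silyloxyfuran gives a regiodefined butenolide alpha-anion equivalent (the triisopropylsilyl group suppresses O-to-C silyl shift), which is alkylated by the allylic bromide at its primary carbon (SN2; the γ-carbon is tertiary and hindered).

Step 9
Reactants: 8 phenyl (4S,5R)-5-{[tert-butyl(dimethyl)silyl]oxy}-4-[(triphenylmethyl)sulfanyl]dec-2-ynoate; 13 {[3-(3-methylbut-2-en-1-yl)furan-2-yl]oxy}tri(propan-2-yl)silane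
Product: 15 phenyl 3-hydroxy-2-[(1S,2R)-2-{[tert-butyl(dimethyl)silyl]oxy}-1-[(triphenylmethyl)sulfanyl]heptyl]-5-(3-methylbut-2-en-1-yl)-6-{[tri(propan-2-yl)silyl]oxy}benzoate, via oxanorbornadiene cycloadduct 14 (not isolated)
Conditions: 13 (1.5 equiv), BHT (cat.), PhMe (1 M), 90 °C, sealed tube, argon; then SiO2, CH2Cl2, rt if 14 persists
Reagents that add atoms: none
Why: Normal-electron-demand Diels–Alder reaction of the electron-rich furan 13 with the alkynoate 8; the closest known reaction type is the cycloaddition of 2-alkoxy- and 2-silyloxyfurans with acetylenic esters, which gives hydroquinone mono-ethers. The six-membered carbocycle is closed by a concerted, asynchronous, suprafacial [4+2] addition (furan C5 to the alkyne β-carbon leading, furan C2 to the α-carbon following), giving the 7-oxabicyclo[2.2.1]heptadiene 14. In 14 the bridgehead carbon bearing the silyloxy group is a ketal carbon, so the oxygen bridge ionises only there and loss of the other bridgehead proton aromatises the ring: the furan oxygen becomes the free phenol next to the side chain and the silyloxy group stays next to the ester. The selectivity needed is regiochemical; it is secured by matching the largest HOMO coefficient of 13 (C5) with the largest LUMO coefficient of 8 (β-carbon), and sterically by joining the unsubstituted furan terminus to the branched alkyne carbon. No new stereocentre survives: the two bridgehead centres of 14 form without control and are destroyed on aromatisation, so both facial isomers converge on 15. The two existing stereocentres are spectators because the medium is neutral and aprotic, so the acidic γ-hydrogen is not exchanged, and the prenyl double bond is too electron-rich to compete as dienophile. One operation thus fixes all five ring substituents, differentiates the two phenolic oxygens, and leaves the oxygen ortho to the prenyl group silylated, which blocks chroman formation.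

Step 10
Reactants: 15 phenyl 3-hydroxy-2-[(1S,2R)-2-{[tert-butyl(dimethyl)silyl]oxy}-1-[(triphenylmethyl)sulfanyl]heptyl]-5-(3-methylbut-2-en-1-yl)-6-{[tri(propan-2-yl)silyl]oxy}benzoate
Product: 17 (3S)-3-[(1R)-1-{[tert-butyl(dimethyl)silyl]oxy}hexyl]-4-hydroxy-6-(3-methylbut-2-en-1-yl)-7-{[tri(propan-2-yl)silyl]oxy}-2-benzothiophen-1(3H)-one, via free thiol 16 (not isolated)
Conditions: TFA (5 vol %), Et3SiH (3 equiv), CH2Cl2, 0 °C; then iPr2NEt (to pH 8), 0 °C to rt, argon
Reagents that add atoms: none
Why: Trityl sulfides ionise in dilute acid and the trityl cation is reduced irreversibly by the silane; on neutralisation the benzylic thiol attacks the neighbouring phenyl ester (5-exo-trig acyl transfer, phenoxide leaving) to close the thiolactone. C3 takes no part in bond making or breaking and keeps its configuration, and the silylated C1′ oxygen cannot compete for the acyl group.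

Step 11
Reactants: 17 (3S)-3-[(1R)-1-{[tert-butyl(dimethyl)silyl]oxy}hexyl]-4-hydroxy-6-(3-methylbut-2-en-1-yl)-7-{[tri(propan-2-yl)silyl]oxy}-2-benzothiophen-1(3H)-one
Product: 18 (3S)-4,7-dihydroxy-3-[(1R)-1-hydroxyhexyl]-6-(3-methylbut-2-en-1-yl)-2-benzothiophen-1(3H)-one (asperglaucin A)
Conditions: HF·pyridine, pyridine, THF, 0 °C to rt, argon, degassed solvents
Reagents that add atoms: none
Why: Fluoride cleavage of the aryl and alkyl silyl ethers under mildly acidic, non-nucleophilic conditions should leave the thioester, the acidic C3–H and the prenyl group untouched, and keeps C1′–OH protonated so that no S-to-O acyl shift occurs.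

## Compound list

1 | (E)-oct-2-en-1-ol | CCCCC/C=C/CO | starting material
2 | [(2R,3R)-3-pentyloxiran-2-yl]methanol | OC[C@H]1O[C@@H]1CCCCC | intermediate
3 | (2S,3R)-3-pentyloxirane-2-carbaldehyde | O=C[C@H]1O[C@@H]1CCCCC | intermediate
4 | (2R,3R)-2-ethynyl-3-pentyloxirane | C#C[C@H]1O[C@@H]1CCCCC | intermediate
5 | (3S,4R)-3-[(triphenylmethyl)sulfanyl]non-1-yn-4-ol | C#C[C@H](SC(c1ccccc1)(c1ccccc1)c1ccccc1)[C@H](O)CCCCC | intermediate
6 | tert-butyl(dimethyl){[(3S,4R)-3-[(triphenylmethyl)sulfanyl]non-1-yn-4-yl]oxy}silane | C#C[C@H](SC(c1ccccc1)(c1ccccc1)c1ccccc1)[C@H](O[Si](C)(C)C(C)(C)C)CCCCC | intermediate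
7 | lithium acetylide of 6 (not isolated) | [Li]C#C[C@H](SC(c1ccccc1)(c1ccccc1)c1ccccc1)[C@H](O[Si](C)(C)C(C)(C)C)CCCCC | intermediate
8 | phenyl (4S,5R)-5-{[tert-butyl(dimethyl)silyl]oxy}-4-[(triphenylmethyl)sulfanyl]dec-2-ynoate | O=C(Oc1ccccc1)C#C[C@H](SC(c1ccccc1)(c1ccccc1)c1ccccc1)[C@H](O[Si](C)(C)C(C)(C)C)CCCCC | intermediate
9 | 3-bromofuran-2(5H)-one | O=C1OCC=C1Br | starting material
10 | [(3-bromofuran-2-yl)oxy]tri(propan-2-yl)silane | Brc1ccoc1O[Si](C(C)C)(C(C)C)C(C)C | intermediate
11 | 1-bromo-3-methylbut-2-ene (prenyl bromide) | CC(C)=CCBr | starting material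
12 | {2-[tri(propan-2-yl)silyl]oxyfuran-3-yl}lithium (not isolated) | [Li]c1ccoc1O[Si](C(C)C)(C(C)C)C(C)C | intermediate
13 | {[3-(3-methylbut-2-en-1-yl)furan-2-yl]oxy}tri(propan-2-yl)silane | CC(C)=CCc1ccoc1O[Si](C(C)C)(C(C)C)C(C)C | intermediate
14 | phenyl 3-[(1S,2R)-2-{[tert-butyl(dimethyl)silyl]oxy}-1-[(triphenylmethyl)sulfanyl]heptyl]-6-(3-methylbut-2-en-1-yl)-1-{[tri(propan-2-yl)silyl]oxy}-7-oxabicyclo[2.2.1]hepta-2,5-diene-2-carboxylate (both bridgehead diastereomers, not isolated) | O=C(Oc1ccccc1)C1=C([C@H](SC(c2ccccc2)(c2ccccc2)c2ccccc2)[C@H](O[Si](C)(C)C(C)(C)C)CCCCC)C2C=C(CC=C(C)C)C1(O[Si](C(C)C)(C(C)C)C(C)C)O2 | intermediate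
15 | phenyl 3-hydroxy-2-[(1S,2R)-2-{[tert-butyl(dimethyl)silyl]oxy}-1-[(triphenylmethyl)sulfanyl]heptyl]-5-(3-methylbut-2-en-1-yl)-6-{[tri(propan-2-yl)silyl]oxy}benzoate | O=C(Oc1ccccc1)c1c([C@H](SC(c2ccccc2)(c2ccccc2)c2ccccc2)[C@H](O[Si](C)(C)C(C)(C)C)CCCCC)c(O)cc(CC=C(C)C)c1O[Si](C(C)C)(C(C)C)C(C)C | intermediate
16 | phenyl 3-hydroxy-2-[(1S,2R)-2-{[tert-butyl(dimethyl)silyl]oxy}-1-sulfanylheptyl]-5-(3-methylbut-2-en-1-yl)-6-{[tri(propan-2-yl)silyl]oxy}benzoate (not isolated) | O=C(Oc1ccccc1)c1c([C@H](S)[C@H](O[Si](C)(C)C(C)(C)C)CCCCC)c(O)cc(CC=C(C)C)c1O[Si](C(C)C)(C(C)C)C(C)C | intermediate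
17 | (3S)-3-[(1R)-1-{[tert-butyl(dimethyl)silyl]oxy}hexyl]-4-hydroxy-6-(3-methylbut-2-en-1-yl)-7-{[tri(propan-2-yl)silyl]oxy}-2-benzothiophen-1(3H)-one | CCCCC[C@@H](O[Si](C)(C)C(C)(C)C)[C@H]1SC(=O)c2c(O[Si](C(C)C)(C(C)C)C(C)C)c(CC=C(C)C)cc(O)c21 | intermediate
18 | (3S)-4,7-dihydroxy-3-[(1R)-1-hydroxyhexyl]-6-(3-methylbut-2-en-1-yl)-2-benzothiophen-1(3H)-one (asperglaucin A) | CCCCC[C@@H](O)[C@H]1SC(=O)c2c(O)c(CC=C(C)C)cc(O)c21 | target

## Step count and least certain steps

Total: 11 steps. Longest linear sequence: 9 steps (steps 1 to 6, then 9, 10, 11); the furan branch (steps 7 and 8) joins at step 9.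

**Step 9 (key step).** The most likely failure is a cycloaddition that is too slow at the branched, trityl-shielded alkyne carbon, so that thermal loss of the silyl group from 13 or isomerisation of 8 to an allenoate wins. Wrong regiochemistry is unlikely because polarity and sterics point the same way. Fallback (sets out from 4, returns at 18): 4 is deprotonated with n-BuLi and acylated with phenyl chloroformate to phenyl 3-[(2R,3R)-3-pentyloxiran-2-yl]prop-2-ynoate F1, a much smaller and more electrophilic dienophile. Cycloaddition of F1 with 13 as in step 9, followed in the same flask by silylation of the new phenol (TBSCl, imidazole), should give the bis-silylated aryl epoxide F2. NaSH (1.1 equiv, DMF, 0 °C) then introduces sulfur after the ring is made: attack at the benzylic epoxide carbon with inversion and closure onto the phenyl ester (either order converges) should give the thiolactone F3 with the same (3S,1′R) configuration. HF·pyridine then removes both aryl silyl ethers to reach 18. The price is that the C–S bond is again made at a benzylic carbon.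

**Step 4.** The very bulky thiolate may open the epoxide slowly or partly at the wrong carbon, and any excess base may isomerise the propargylic sulfide to an allene. Fallback (sets out from 4, returns at 5): thioacetic acid, small and weakly acidic with no base present, opens 4 at the propargylic carbon to S-[(3S,4R)-4-hydroxynon-1-yn-3-yl] ethanethioate F4 (an S-to-O acetyl shift would be harmless). K2CO3 (cat.) in degassed MeOH then gives (3S,4R)-3-sulfanylnon-1-yn-4-ol F5, which is S-tritylated with Ph3COH and a catalytic amount of TFA to give 5.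

**Step 6.** Proton transfer from the γ-carbon of the new ynoate to unreacted acetylide (epimerisation at C4 or allenoate formation) and double addition of acetylide to the reactive phenyl ester are the risks. Fallback (sets out from 6 through 7, returns at 8): the acetylide 7 is quenched with CO2; the carboxylate does not acidify the γ-hydrogen. Acidic work-up gives (4S,5R)-5-{[tert-butyl(dimethyl)silyl]oxy}-4-[(triphenylmethyl)sulfanyl]dec-2-ynoic acid F6, which is esterified with phenol and dicyclohexylcarbodiimide (no amine base) to 8.

**Step 10.** Acid may attack the prenyl double bond (addition or ionic hydrogenation) or partly remove the C1′ silyl ether, after which the six-membered lactone can close; base used for ring closure may epimerise C3. Fallback (sets out from 15, returns at 17): AgNO3 and pyridine in MeOH/THF cleave the S–trityl bond without acid to the silver thiolate of 16 F7, the trityl group leaving as its methyl ether. Brief treatment with dilute HCl precipitates AgCl and frees thiol 16, which closes to 17 on neutralisation as in step 10.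

## Further compounds

F1 | step 9 | phenyl 3-[(2R,3R)-3-pentyloxiran-2-yl]prop-2-ynoate | O=C(Oc1ccccc1)C#C[C@H]1O[C@@H]1CCCCC
F2 | step 9 | phenyl 3-{[tert-butyl(dimethyl)silyl]oxy}-5-(3-methylbut-2-en-1-yl)-2-[(2R,3R)-3-pentyloxiran-2-yl]-6-{[tri(propan-2-yl)silyl]oxy}benzoate | O=C(Oc1ccccc1)c1c([C@H]2O[C@@H]2CCCCC)c(O[Si](C)(C)C(C)(C)C)cc(CC=C(C)C)c1O[Si](C(C)C)(C(C)C)C(C)C
F3 | step 9 | (3S)-4-{[tert-butyl(dimethyl)silyl]oxy}-3-[(1R)-1-hydroxyhexyl]-6-(3-methylbut-2-en-1-yl)-7-{[tri(propan-2-yl)silyl]oxy}-2-benzothiophen-1(3H)-one | CCCCC[C@@H](O)[C@H]1SC(=O)c2c(O[Si](C(C)C)(C(C)C)C(C)C)c(CC=C(C)C)cc(O[Si](C)(C)C(C)(C)C)c21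
F4 | step 4 | S-[(3S,4R)-4-hydroxynon-1-yn-3-yl] ethanethioate | C#C[C@H](SC(C)=O)[C@H](O)CCCCC
F5 | step 4 | (3S,4R)-3-sulfanylnon-1-yn-4-ol | C#C[C@H](S)[C@H](O)CCCCC
F6 | step 6 | (4S,5R)-5-{[tert-butyl(dimethyl)silyl]oxy}-4-[(triphenylmethyl)sulfanyl]dec-2-ynoic acid | OC(=O)C#C[C@H](SC(c1ccccc1)(c1ccccc1)c1ccccc1)[C@H](O[Si](C)(C)C(C)(C)C)CCCCC
F7 | step 10 | silver thiolate of 16 | O=C(Oc1ccccc1)c1c([C@H](S[Ag])[C@H](O[Si](C)(C)C(C)(C)C)CCCCC)c(O)cc(CC=C(C)C)c1O[Si](C(C)C)(C(C)C)C(C)C
A1 | alternative 1 | methyl 2-[(E)-hept-1-en-1-yl]-3,6-dimethoxybenzoate | CCCCC/C=C/c1c(OC)ccc(OC)c1C(=O)OC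
A2 | alternative 1 | methyl 3,6-dimethoxy-2-[(2R,3R)-3-pentyloxiran-2-yl]benzoate | COC(=O)c1c(OC)ccc(OC)c1[C@H]1O[C@@H]1CCCCC
A3 | alternative 1 | (3S)-3-[(1R)-1-hydroxyhexyl]-4,7-dimethoxy-2-benzothiophen-1(3H)-one | CCCCC[C@@H](O)[C@H]1SC(=O)c2c(OC)ccc(OC)c21
A4 | alternative 2 | rac-3-hexanoyl-4,7-bis(methoxymethoxy)-6-(3-methylbut-2-en-1-yl)-2-benzothiophen-1(3H)-one | CCCCCC(=O)C1SC(=O)c2c(OCOC)c(CC=C(C)C)cc(OCOC)c21
A5 | alternative 2 | (3S)-3-[(1R)-1-hydroxyhexyl]-4,7-bis(methoxymethoxy)-6-(3-methylbut-2-en-1-yl)-2-benzothiophen-1(3H)-one | CCCCC[C@@H](O)[C@H]1SC(=O)c2c(OCOC)c(CC=C(C)C)cc(OCOC)c21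
A6 | alternative 3 | pentacarbonyl(1-methoxy-5-methyl-2-methylidenehex-4-en-1-ylidene)chromium | COC(=[Cr])C(=C)CC=C(C)C.[C-]#[O+].[C-]#[O+].[C-]#[O+].[C-]#[O+].[C-]#[O+]
A7 | alternative 3 | phenyl 3-hydroxy-6-methoxy-2-[(1S,2R)-2-{[tert-butyl(dimethyl)silyl]oxy}-1-[(triphenylmethyl)sulfanyl]heptyl]-5-(3-methylbut-2-en-1-yl)benzoate | O=C(Oc1ccccc1)c1c([C@H](SC(c2ccccc2)(c2ccccc2)c2ccccc2)[C@H](O[Si](C)(C)C(C)(C)C)CCCCC)c(O)cc(CC=C(C)C)c1OC
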